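**Retrosynthetic overview** (ring atoms of the target: O1, C2 aryl, C3 CH2OH, C4 aroyl, C5)
1. C2–aryl bond, made last: arylzinc substitution of a 2-sulfonyl oxolane through its oxocarbenium ion, aryl entering cis to the C3 CH2OH arm and trans to the C4 aroyl group.
2. Oxolane ring: ozonolysis of an (E)-propenyl group to the C2 aldehyde, which closes on the C5 hydroxyl as a lactol; then OH to SO2Ph.
3. C4 aroyl and C3 CH2OH: aryllithium opening of a trans-3-(hydroxymethyl)-4-propenyl-γ-butyrolactone (lactone C=O becomes the ketone, lactone CH2O becomes the free CH2OH).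
4. C4–C5: trans aldol of the lactone enolate with CH2O. C3–C4 bond and C3 configuration: Johnson–Claisen rearrangement of an (E)-allylic alcohol with 1,3-chirality transfer from its carbinol centre.
5. Allylic alcohol: cross-metathesis of (R)-but-3-en-2-ol with (Z)-but-2-ene-1,4-diyl diacetate. Ring order: γ-lactone (step 2, opened in step 4), then the oxolane (step 5); both arene rings are bought.

Assumption: (R)-but-3-en-2-ol is bought as the single enantiomer, and a sequence run in one flask without isolation counts as one step.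

**Step 1**
Reactants: 1 (R)-but-3-en-2-ol; 2 (Z)-but-2-ene-1,4-diyl diacetate
Product: 3 (2E,4R)-4-hydroxypent-2-en-1-yl acetate
Conditions: second-generation Grubbs catalyst RuCl2(=CHPh)(PCy3)(H2IMes) (3 mol %), 2 (2 equiv), CH2Cl2, 40 °C
Reagents that add atoms: none
Why: Olefin cross-metathesis of a terminal alkene with a symmetrical internal alkene gives the thermodynamically favoured E-alkene and leaves the carbinol stereocentre untouched.

**Step 2**
Reactants: 3 (2E,4R)-4-hydroxypent-2-en-1-yl acetate
Product: 6 (4R)-4-[(E)-prop-1-en-1-yl]oxolan-2-one, via ketene acetal 4 (not isolated), via Claisen ester 5 (not isolated)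
Conditions: MeC(OEt)3 (6 equiv), EtCO2H (5 mol %), 140 °C, EtOH distilled off; then K2CO3 (0.2 equiv), MeOH, rt; then 1 M HCl
Reagents that add atoms: triethyl orthoacetate, CC(OCC)(OCC)OCC
Why: The Johnson–Claisen [3,3]-sigmatropic rearrangement, through a chair transition state with the methyl group pseudo-equatorial, forms the C3–C4 bond and transfers the carbinol configuration to the new stereocentre (R, E-propenyl), after which acetate methanolysis lets the freed alcohol lactonise onto the ester.

**Step 3**
Reactants: 6 (4R)-4-[(E)-prop-1-en-1-yl]oxolan-2-one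
Product: 8 (3R,4S)-3-(hydroxymethyl)-4-[(E)-prop-1-en-1-yl]oxolan-2-one, via lithium enolate 7 (not isolated)
Conditions: LiN(i-Pr)2 (1.1 equiv), THF, −78 °C; then CH2O gas (cracked paraformaldehyde), −78 to −40 °C; aq NH4Cl
Reagents that add atoms: formaldehyde, C=O
Why: Aldol addition of the lactone lithium enolate to monomeric formaldehyde takes place on the face anti to the neighbouring propenyl group and so gives the 3,4-trans lactone.

**Step 4**
Reactants: 8 (3R,4S)-3-(hydroxymethyl)-4-[(E)-prop-1-en-1-yl]oxolan-2-one; 9 5-bromo-1,2,3-trimethoxybenzene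
Product: 11 (2R,3S,4E)-2,3-bis(hydroxymethyl)-1-(3,4,5-trimethoxyphenyl)hex-4-en-1-one, via aryllithium 10 (not isolated)
Conditions: 9 (2.4 equiv), n-BuLi (2.4 equiv), THF, −78 °C; then 8, −78 °C; aq NH4Cl at −78 °C
Reagents that add atoms: none
Why: Bromine–lithium exchange and 1,2-addition of the aryllithium to the lactone carbonyl give a lithium hemiketalate that is stable at −78 °C, so the reaction stops at the aryl ketone and frees the lactone CH2OH without touching either stereocentre (one equivalent is spent on the hydroxyl).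

**Step 5**
Reactants: 11 (2R,3S,4E)-2,3-bis(hydroxymethyl)-1-(3,4,5-trimethoxyphenyl)hex-4-en-1-one
Product: 13 [(3R,4S)-5-hydroxy-4-(hydroxymethyl)oxolan-3-yl](3,4,5-trimethoxyphenyl)methanone, via ozonide 12 (not isolated)
Conditions: O3, CH2Cl2, −78 °C; then PPh3, −78 °C to rt
Reagents that add atoms: ozone, [O-][O+]=O
Why: Ozonolysis with reductive work-up turns the propenyl group into the C2 aldehyde, which closes at once on the C5 hydroxyl to the five-membered lactol, while the ketone-deactivated arene is not attacked.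

**Step 6**
Reactants: 13 [(3R,4S)-5-hydroxy-4-(hydroxymethyl)oxolan-3-yl](3,4,5-trimethoxyphenyl)methanone
Product: 14 [(3R,4S)-5-(benzenesulfonyl)-4-(hydroxymethyl)oxolan-3-yl](3,4,5-trimethoxyphenyl)methanone
Conditions: PhSO2H (2 equiv), CaCl2, CH2Cl2, rt
Reagents that add atoms: benzenesulfinic acid, OS(=O)c1ccccc1
Why: Acid-promoted exchange of the anomeric hydroxyl for sulfinate through the cyclic oxocarbenium ion gives the 2-sulfonyl cyclic ether, whose anomeric mixture does not matter because C2 becomes planar again in the next step.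

**Step 7**
Reactants: 14 [(3R,4S)-5-(benzenesulfonyl)-4-(hydroxymethyl)oxolan-3-yl](3,4,5-trimethoxyphenyl)methanone; 15 3,4,5-trimethoxyphenylmagnesium bromide
Product: 17 [(3R,4S,5S)-4-(hydroxymethyl)-5-(3,4,5-trimethoxyphenyl)oxolan-3-yl](3,4,5-trimethoxyphenyl)methanone (target), via arylzinc bromide 16 (not isolated)
Conditions: 15 (3 equiv), ZnBr2 (3.3 equiv), THF, 0 °C; then 14, rt; aq NH4Cl
Reagents that add atoms: none
Why: Substitution of the 2-sulfonyl ether by the arylzinc goes through the ZnBr2-generated oxocarbenium ion, which adopts the envelope with both ring substituents pseudo-equatorial and is attacked from the inside face, so the aryl group ends cis to the C3 CH2OH arm and trans to the C4 aroyl group (C2 = S) while the arylzinc leaves the ketone alone.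

**Compound list**
1 | (R)-but-3-en-2-ol | C[C@@H](O)C=C | starting material
2 | (Z)-but-2-ene-1,4-diyl diacetate | CC(=O)OC/C=C\COC(C)=O | starting material
3 | (2E,4R)-4-hydroxypent-2-en-1-yl acetate | C[C@@H](O)/C=C/COC(C)=O | intermediate
4 | (2E,4R)-4-[(1-ethoxyethenyl)oxy]pent-2-en-1-yl acetate (ketene acetal, not isolated) | C=C(OCC)O[C@H](C)/C=C/COC(C)=O | intermediate
5 | ethyl (3R,4E)-3-(acetyloxymethyl)hex-4-enoate (not isolated) | CCOC(=O)C[C@@H](COC(C)=O)/C=C/C | intermediate
6 | (4R)-4-[(E)-prop-1-en-1-yl]oxolan-2-one | C/C=C/[C@H]1CC(=O)OC1 | intermediate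
7 | lithium (4S)-4-[(E)-prop-1-en-1-yl]-4,5-dihydrofuran-2-olate (enolate of 6, not isolated) | C/C=C/[C@H]1C=C(O[Li])OC1 | intermediate
8 | (3R,4S)-3-(hydroxymethyl)-4-[(E)-prop-1-en-1-yl]oxolan-2-one | C/C=C/[C@H]1[C@H](CO)C(=O)OC1 | intermediate
9 | 5-bromo-1,2,3-trimethoxybenzene | COc1cc(Br)cc(OC)c1OC | starting material
10 | (3,4,5-trimethoxyphenyl)lithium (not isolated) | [Li]c1cc(OC)c(OC)c(OC)c1 | intermediate
11 | (2R,3S,4E)-2,3-bis(hydroxymethyl)-1-(3,4,5-trimethoxyphenyl)hex-4-en-1-one (in equilibrium with its five-membered hemiketal) | C/C=C/[C@H](CO)[C@H](CO)C(=O)c1cc(OC)c(OC)c(OC)c1 | intermediate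
12 | ozonide of 11: (2R,3S)-2,3-bis(hydroxymethyl)-3-(5-methyl-1,2,4-trioxolan-3-yl)-1-(3,4,5-trimethoxyphenyl)propan-1-one (not isolated) | CC1OOC(O1)[C@H](CO)[C@H](CO)C(=O)c2cc(OC)c(OC)c(OC)c2 | intermediate
13 | [(3R,4S)-5-hydroxy-4-(hydroxymethyl)oxolan-3-yl](3,4,5-trimethoxyphenyl)methanone (anomer mixture) | O=C(c1cc(OC)c(OC)c(OC)c1)[C@H]1COC(O)[C@@H]1CO | intermediate
14 | [(3R,4S)-5-(benzenesulfonyl)-4-(hydroxymethyl)oxolan-3-yl](3,4,5-trimethoxyphenyl)methanone (anomer mixture) | O=C(c1cc(OC)c(OC)c(OC)c1)[C@H]1COC(S(=O)(=O)c2ccccc2)[C@@H]1CO | intermediate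
15 | 3,4,5-trimethoxyphenylmagnesium bromide (THF solution) | COc1cc([Mg]Br)cc(OC)c1OC | starting material
16 | bromo(3,4,5-trimethoxyphenyl)zinc (not isolated) | COc1cc([Zn]Br)cc(OC)c1OC | intermediate
17 | [(3R,4S,5S)-4-(hydroxymethyl)-5-(3,4,5-trimethoxyphenyl)oxolan-3-yl](3,4,5-trimethoxyphenyl)methanone | COc1cc(C(=O)[C@H]2CO[C@H](c3cc(OC)c(OC)c(OC)c3)[C@@H]2CO)cc(OC)c1OC | target

**Step count**
Total steps: 7. Longest linear sequence: 7 (the route is linear; 2, 9 and 15 are bought).

**Steps most likely to fail** (in rising step number; step 7 carries the most risk)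

Step 1. The cross-metathesis with the allylic diacetate may leave some Z-alkene, which step 2 would turn into the enantiomeric lactone, and ruthenium hydrides can isomerise the allylic alcohol. The fallback sets out from 1 and comes back at 3. Cross-metathesis of 1 with methyl acrylate under the same ruthenium catalyst gives only the E-enoate, methyl (2E,4R)-4-hydroxypent-2-enoate F1. Reduction with i-Bu2AlH (CH2Cl2, −78 °C) gives (2E,4R)-pent-2-ene-1,4-diol F2. AcCl with 2,4,6-collidine at −78 °C then acetylates only the primary hydroxyl and gives 3.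

Step 4. The aryllithium may enolise the hindered lactone or add twice, and the β-hydroxy ketone 11 can lose water or formaldehyde if it meets base. The fallback sets out from 8 and comes back at 11. The lactone is first opened with Me2AlN(OMe)Me (from MeNH(OMe)·HCl and Me3Al, CH2Cl2) to the Weinreb amide (2R,3S,4E)-2,3-bis(hydroxymethyl)-N-methoxy-N-methylhex-4-enamide F3. Addition of 10 (4 equiv, THF, −78 to 0 °C) then gives a chelated adduct that cannot over-add and releases 11 on work-up.

Step 7. The arylzinc has to take the oxocarbenium ion in the presence of a free hydroxyl and an aryl ketone, and the cis selectivity rests on a conformational preference that is precedented for alkyl and aryl ring substituents but not for a C4 acyl group. A retro-oxa-Michael opening at C4–C5 is a further danger. A C4 epimer, should any form, returns to 17 with DBU, because C4 is α to the ketone and trans is the stable arrangement. The fallback sets out from 14 and comes back at 17; it delivers the aryl group from a silicon tether. 15 and Me2SiCl2 give chloro(dimethyl)(3,4,5-trimethoxyphenyl)silane F4. This silylates the primary hydroxyl of 14 (imidazole, CH2Cl2) to the dimethyl(3,4,5-trimethoxyphenyl)silyl ether of 14 F5. SnCl4 in CH2Cl2 at −78 °C ionises the sulfone, and the tethered arene is transferred by ipso-substitution to C2, necessarily on the face of the CH2O arm. This leaves the chloro(dimethyl)silyl ether of 17 F6, which the aqueous KF work-up cleaves to 17.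

**Further compounds**
F1 | step 1 | methyl (2E,4R)-4-hydroxypent-2-enoate | C[C@@H](O)/C=C/C(=O)OC
F2 | step 1 | (2E,4R)-pent-2-ene-1,4-diol | C[C@@H](O)/C=C/CO
F3 | step 4 | (2R,3S,4E)-2,3-bis(hydroxymethyl)-N-methoxy-N-methylhex-4-enamide | C/C=C/[C@H](CO)[C@H](CO)C(=O)N(C)OC
F4 | step 7 | chloro(dimethyl)(3,4,5-trimethoxyphenyl)silane | COc1cc([Si](C)(C)Cl)cc(OC)c1OC
F5 | step 7 | dimethyl(3,4,5-trimethoxyphenyl)silyl ether of 14 | O=C(c1cc(OC)c(OC)c(OC)c1)[C@H]1COC(S(=O)(=O)c2ccccc2)[C@@H]1CO[Si](C)(C)c1cc(OC)c(OC)c(OC)c1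
F6 | step 7 | chloro(dimethyl)silyl ether of 17 | COc1cc(C(=O)[C@H]2CO[C@H](c3cc(OC)c(OC)c(OC)c3)[C@@H]2CO[Si](C)(C)Cl)cc(OC)c1OC
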